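**Plan**

- Chain numbering: C1 (ester) to C5 (benzylic CH2); ring A is the 4-hydroxyphenyl on C3, ring B the 4-hydroxy-3-prenylphenyl on C5. The C4 ketone lies within five-membered reach of the C1 carboxyl oxygen (O–C1–C2–C3–C4), so a C4≡C5 alkyne conjugated to ring B can stand in for the ketone and be oxygenated at C4 only.
- Retrosynthetic cuts, in order: the C1–OMe bond (methanolysis of an enol lactone), the lactone O–C4 bond (cycloisomerisation of a 4-alkynoic acid), the C5–ring B bond (Sonogashira), the C3–C4 bond (alkynylalane opening of a cis-epoxy alcohol), the ring A–C3 bond (Sonogashira with propargyl alcohol) and the prenyl–ring B bond.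
- Forward: ring A is built into a (Z)-cinnamyl alcohol and its cis-epoxide; the two alkyne carbons are added at C3; the terminal alkyne is joined to the ring B iodide; C1 is oxidised to the acid. The only ring formed, the butyrolactone, arises in the key step and is reopened by methanol.
- Stereochemistry: C2 comes from the Sharpless epoxidation with L-(+)-diethyl tartrate; C3 comes from SN2 inversion at the benzylic epoxide carbon (cis-epoxide gives the anti C2/C3 pair). C3 stays a non-enolisable propargylic methine until the ketone is unveiled in the last two steps.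

Key step: step 13

Remark on the chemistry: ring A is carried as its pivalate through the epoxide stages, because an acyloxyaryl group stabilises a benzylic cation far less than a silyloxyaryl group; the pivalate is exchanged for a silyl ether before the key step. Abbreviations: TBS = tert-butyldimethylsilyl, Piv = pivaloyl, prenyl = 3-methylbut-2-en-1-yl.

**Route**

Step 1
Reactants: 1 4-iodophenol
Product: 2 4-iodophenyl pivalate
Conditions: PivCl, Et3N, DMAP (cat.), CH2Cl2, 0 °C to rt
Reagents that add atoms: pivaloyl chloride, CC(C)(C)C(Cl)=O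
Why: DMAP-catalysed O-acylation of a phenol; the hindered aryl ester should survive the coupling, titanium alkoxide and alane steps and makes ring A a poorer cation-stabilising group than a silyl ether would.

Step 2
Reactants: 2 4-iodophenyl pivalate; 3 propargyl alcohol
Product: 4 4-(3-hydroxyprop-1-yn-1-yl)phenyl pivalate
Conditions: PdCl2(PPh3)2 (cat.), CuI (cat.), Et3N, THF, rt
Reagents that add atoms: none
Why: Sonogashira coupling of an aryl iodide with a terminal alkyne at room temperature, which tolerates the free propargylic hydroxyl and the aryl ester.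

Step 3
Reactants: 4 4-(3-hydroxyprop-1-yn-1-yl)phenyl pivalate
Product: 5 4-[(Z)-3-hydroxyprop-1-en-1-yl]phenyl pivalate
Conditions: H2 (1 atm), Pd/CaCO3 poisoned with Pb(OAc)2, quinoline, EtOAc, rt
Reagents that add atoms: none
Why: Lindlar semihydrogenation, in which syn delivery of hydrogen on the poisoned palladium surface should give the (Z)-allylic alcohol and stop at the alkene.

Step 4
Reactants: 5 4-[(Z)-3-hydroxyprop-1-en-1-yl]phenyl pivalate
Product: 6 4-[(2R,3S)-3-(hydroxymethyl)oxiran-2-yl]phenyl pivalate (cis-epoxy alcohol; 2S,3R in glycidol numbering)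
Conditions: Ti(OiPr)4, L-(+)-diethyl tartrate, t-BuOOH, 4 Å molecular sieves, CH2Cl2, −20 °C
Reagents that add atoms: tert-butyl hydroperoxide, CC(C)(C)OO
Why: Sharpless asymmetric epoxidation, in which the titanium tartrate complex binds the allylic alcohol and delivers oxygen to one alkene face, so that L-(+)-tartrate sets the C2 configuration (2S in the epoxy alcohol) and the Z geometry fixes the cis relationship.

Step 5
Reactants: 6 cis-epoxy alcohol; 7 ethynyltrimethylsilane
Product: 8 (2R,3R)-3-[4-(pivaloyloxy)phenyl]-5-(trimethylsilyl)pent-4-yne-1,2-diol (anti)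
Conditions: 7 (4 equiv), n-BuLi, toluene, 0 °C; Et2AlCl, 0 °C; then 6, toluene–CH2Cl2, 0 °C to rt
Reagents that add atoms: none
Why: Opening of a 2,3-epoxy alcohol by a diethylalkynylalane, in which the aluminium alkoxide of the C1 hydroxyl and aluminium activation of the epoxide direct the alkynyl group to the benzylic C3 from the side opposite the C–O bond, so that inversion at C3 of the cis-epoxide gives the anti 1,2-diol with C2 untouched.

Step 6
Reactants: 8 anti diol
Product: 9 (2R,3S)-3-(4-hydroxyphenyl)pent-4-yne-1,2-diol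
Conditions: K2CO3, MeOH, rt
Reagents that add atoms: none
Why: Base-mediated methanolysis, which should remove the alkynyl silane (protiodesilylation) and the aryl pivalate (transesterification) in one operation without touching the non-acidic propargylic methine.

Step 7
Reactants: 9 (2R,3S)-3-(4-hydroxyphenyl)pent-4-yne-1,2-diol
Product: 10 (2R,3S)-1,2-bis(TBS-oxy)-3-[4-(TBS-oxy)phenyl]pent-4-yne
Conditions: TBSOTf, 2,6-lutidine, CH2Cl2, −78 to 0 °C
Reagents that add atoms: tert-butyldimethylsilyl trifluoromethanesulfonate, CC(C)(C)[Si](C)(C)OS(=O)(=O)C(F)(F)F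
Why: Exhaustive O-silylation with a silyl triflate and a hindered pyridine base, which is reactive enough for the hindered secondary hydroxyl and leaves the terminal alkyne C–H alone.

Step 8
Reactants: 1 4-iodophenol; 11 prenyl bromide
Product: 12 4-iodo-2-prenylphenol
Conditions: NaH, toluene, 0 °C; then 11, rt
Reagents that add atoms: none
Why: ortho-C-alkylation of a sodium phenoxide in a non-polar solvent, where the tight ion pair steers the allylic bromide to the ring carbon next to oxygen and the para position is blocked by iodine.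

Step 9
Reactants: 12 4-iodo-2-prenylphenol
Product: 13 tert-butyl(4-iodo-2-prenylphenoxy)dimethylsilane
Conditions: TBSCl, imidazole, DMF, rt
Reagents that add atoms: tert-butyldimethylsilyl chloride, CC(C)(C)[Si](C)(C)Cl
Why: Imidazole-promoted silylation of a phenol (Corey conditions), which also blocks later cyclisation of the phenol onto the prenyl group.

Step 10
Reactants: 10 tris-TBS terminal alkyne; 13 ring B aryl iodide
Product: 14 (2R,3R)-1,2-bis(TBS-oxy)-3-[4-(TBS-oxy)phenyl]-5-[4-(TBS-oxy)-3-prenylphenyl]pent-4-yne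
Conditions: PdCl2(PPh3)2 (cat.), CuI (cat.), Et3N, THF, rt to 40 °C
Reagents that add atoms: none
Why: Sonogashira coupling (oxidative addition of the aryl iodide to zerovalent palladium, transmetalation from the copper acetylide, reductive elimination), mild enough to leave the prenyl alkene and the propargylic stereocentre alone.

Step 11
Reactants: 14 tetra-TBS alkyne
Product: 15 (2R,3R)-2-(TBS-oxy)-3-[4-(TBS-oxy)phenyl]-5-[4-(TBS-oxy)-3-prenylphenyl]pent-4-yn-1-ol
Conditions: CSA (cat.), MeOH–CH2Cl2, 0 °C
Reagents that add atoms: none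
Why: Acid-catalysed methanolysis of silyl ethers under steric control, in which the primary alkyl TBS ether is cleaved well before the secondary one and aryl TBS ethers are inert to mild acid.

Step 12
Reactants: 15 primary alcohol
Product: 17 (2R,3R)-2-(TBS-oxy)-3-[4-(TBS-oxy)phenyl]-5-[4-(TBS-oxy)-3-prenylphenyl]pent-4-ynoic acid, via aldehyde 16 (not isolated)
Conditions: TEMPO (cat.), PhI(OAc)2, MeCN–CH2Cl2–H2O, rt
Reagents that add atoms: water, O
Why: Oxoammonium-mediated oxidation of a primary alcohol to the acid through the aldehyde and its hydrate (TEMPO with PhI(OAc)2 in wet solvent), which uses no hypochlorite and should therefore spare the prenyl alkene, the alkyne and the silyl ethers.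

Step 13
Reactants: 17 alkynoic acid
Product: 18 (3R,4S,5Z)-3-(TBS-oxy)-4-[4-(TBS-oxy)phenyl]-5-{[4-(TBS-oxy)-3-prenylphenyl]methylidene}dihydrofuran-2(3H)-one (cis-3,4)
Conditions: AuCl (5 mol %), K2CO3 (10 mol %), MeCN, rt
Reagents that add atoms: none
Why: AuCl (monovalent gold) binds the C4≡C5 alkyne, the C1 carboxylate attacks C4 from the side opposite the metal, and protodeauration of the vinylgold species by the next molecule of acid releases the enol lactone and regenerates catalyst and carboxylate. The closest known reaction type is the gold- or palladium-catalysed cycloisomerisation of 4-alkynoic acids to (Z)-5-ylidene butyrolactones. The butyrolactone closes in the 5-exo-dig mode with formation of the O–C4 bond. No stereocentre is created; the (Z) geometry follows from anti addition of oxygen and hydrogen across the alkyne, and C2 and C3 are carried through unchanged. The step needs 5-exo over 6-endo closure against the electronic pull of ring B toward C5, and no migration of the exocyclic double bond into the ring. The short tether that reaches C4 through a five-membered ring, the substituents on C2 and C3 that favour the compact ring, the C2 silyl ether that removes the only competing oxygen nucleophile, and the carbonate-buffered acid-free medium should secure both.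

Step 14
Reactants: 18 enol lactone
Product: 19 methyl (2R,3S)-2-(TBS-oxy)-3-[4-(TBS-oxy)phenyl]-5-[4-(TBS-oxy)-3-prenylphenyl]-4-oxopentanoate
Conditions: MeOH, DMAP (cat.), CH2Cl2, 0 °C to rt
Reagents that add atoms: methanol, CO
Why: Nucleophile-catalysed alcoholysis (transesterification) of an enol ester, in which methanol takes the activated lactone acyl group and the released enol is protonated at C5 to the C4 ketone under conditions too weakly basic to enolise toward C3.

Step 15
Reactants: 19 tris-TBS keto ester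
Product: 20 methyl (2R,3S)-2-hydroxy-5-(4-hydroxy-3-prenylphenyl)-3-(4-hydroxyphenyl)-4-oxopentanoate
Conditions: HF·pyridine, pyridine, THF, 0 °C to rt
Reagents that add atoms: none
Why: Fluoride-mediated desilylation under pyridine-buffered, weakly acidic conditions, which should free the two phenols and the C2 hydroxyl without the base that would trigger retro-aldol cleavage or C3 epimerisation and without the strong acid that would cyclise the prenylphenol.

**Compound list**

1 | 4-iodophenol | Oc1ccc(I)cc1 | starting material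
2 | 4-iodophenyl pivalate | CC(C)(C)C(=O)Oc1ccc(I)cc1 | intermediate
3 | propargyl alcohol | C#CCO | starting material
4 | 4-(3-hydroxyprop-1-yn-1-yl)phenyl pivalate | CC(C)(C)C(=O)Oc1ccc(C#CCO)cc1 | intermediate
5 | 4-[(Z)-3-hydroxyprop-1-en-1-yl]phenyl pivalate | CC(C)(C)C(=O)Oc1ccc(/C=C\CO)cc1 | intermediate
6 | 4-[(2R,3S)-3-(hydroxymethyl)oxiran-2-yl]phenyl pivalate (cis) | OC[C@@H]1O[C@@H]1c1ccc(OC(=O)C(C)(C)C)cc1 | intermediate
7 | ethynyltrimethylsilane | C#C[Si](C)(C)C | starting material
8 | (2R,3R)-3-[4-(pivaloyloxy)phenyl]-5-(trimethylsilyl)pent-4-yne-1,2-diol | OC[C@H](O)[C@@H](C#C[Si](C)(C)C)c1ccc(OC(=O)C(C)(C)C)cc1 | intermediate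
9 | (2R,3S)-3-(4-hydroxyphenyl)pent-4-yne-1,2-diol | OC[C@H](O)[C@@H](C#C)c1ccc(O)cc1 | intermediate
10 | (2R,3S)-1,2-bis(TBS-oxy)-3-[4-(TBS-oxy)phenyl]pent-4-yne | CC(C)(C)[Si](C)(C)OC[C@H](O[Si](C)(C)C(C)(C)C)[C@@H](C#C)c1ccc(O[Si](C)(C)C(C)(C)C)cc1 | intermediate
11 | prenyl bromide | CC(C)=CCBr | starting material
12 | 4-iodo-2-prenylphenol | CC(C)=CCc1cc(I)ccc1O | intermediate
13 | tert-butyl(4-iodo-2-prenylphenoxy)dimethylsilane | CC(C)=CCc1cc(I)ccc1O[Si](C)(C)C(C)(C)C | intermediate
14 | (2R,3R)-1,2-bis(TBS-oxy)-3-[4-(TBS-oxy)phenyl]-5-[4-(TBS-oxy)-3-prenylphenyl]pent-4-yne | CC(C)(C)[Si](C)(C)OC[C@H](O[Si](C)(C)C(C)(C)C)[C@@H](C#Cc1ccc(O[Si](C)(C)C(C)(C)C)c(CC=C(C)C)c1)c1ccc(O[Si](C)(C)C(C)(C)C)cc1 | intermediate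
15 | (2R,3R)-2-(TBS-oxy)-3-[4-(TBS-oxy)phenyl]-5-[4-(TBS-oxy)-3-prenylphenyl]pent-4-yn-1-ol | OC[C@H](O[Si](C)(C)C(C)(C)C)[C@@H](C#Cc1ccc(O[Si](C)(C)C(C)(C)C)c(CC=C(C)C)c1)c1ccc(O[Si](C)(C)C(C)(C)C)cc1 | intermediate
16 | (2R,3R)-2-(TBS-oxy)-3-[4-(TBS-oxy)phenyl]-5-[4-(TBS-oxy)-3-prenylphenyl]pent-4-ynal | O=C[C@H](O[Si](C)(C)C(C)(C)C)[C@@H](C#Cc1ccc(O[Si](C)(C)C(C)(C)C)c(CC=C(C)C)c1)c1ccc(O[Si](C)(C)C(C)(C)C)cc1 | intermediate
17 | (2R,3R)-2-(TBS-oxy)-3-[4-(TBS-oxy)phenyl]-5-[4-(TBS-oxy)-3-prenylphenyl]pent-4-ynoic acid | OC(=O)[C@H](O[Si](C)(C)C(C)(C)C)[C@@H](C#Cc1ccc(O[Si](C)(C)C(C)(C)C)c(CC=C(C)C)c1)c1ccc(O[Si](C)(C)C(C)(C)C)cc1 | intermediate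
18 | (3R,4S,5Z)-3-(TBS-oxy)-4-[4-(TBS-oxy)phenyl]-5-{[4-(TBS-oxy)-3-prenylphenyl]methylidene}dihydrofuran-2(3H)-one | O=C1[C@H](O[Si](C)(C)C(C)(C)C)[C@H](c2ccc(O[Si](C)(C)C(C)(C)C)cc2)/C(=C/c2ccc(O[Si](C)(C)C(C)(C)C)c(CC=C(C)C)c2)O1 | intermediate
19 | methyl (2R,3S)-2-(TBS-oxy)-3-[4-(TBS-oxy)phenyl]-5-[4-(TBS-oxy)-3-prenylphenyl]-4-oxopentanoate | COC(=O)[C@H](O[Si](C)(C)C(C)(C)C)[C@@H](C(=O)Cc1ccc(O[Si](C)(C)C(C)(C)C)c(CC=C(C)C)c1)c1ccc(O[Si](C)(C)C(C)(C)C)cc1 | intermediate
20 | methyl (2R,3S)-2-hydroxy-5-(4-hydroxy-3-prenylphenyl)-3-(4-hydroxyphenyl)-4-oxopentanoate | COC(=O)[C@H](O)[C@@H](C(=O)Cc1ccc(O)c(CC=C(C)C)c1)c1ccc(O)cc1 | target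

**Count and risks**

Total steps: 15. Longest linear sequence: 13 (steps 1–7 and 10–15 from 4-iodophenol); steps 8 and 9 form the ring B branch.

Steps most likely to fail:

1. Step 5 (alkynylalane opening). Ionisation of the aluminium-bound benzylic epoxide could erode the inversion at C3, and some alkynyl delivery to C2 could compete. The fallback sets out from 6 and replaces alkoxide-directed delivery by external attack on a protected epoxide. Silylation of the primary hydroxyl (TBSCl, imidazole, DMF) should give 4-[(2R,3S)-3-(TBS-oxymethyl)oxiran-2-yl]phenyl pivalate F1. Lithium (trimethylsilyl)acetylide with BF3·OEt2 in THF at −78 °C (Yamaguchi–Hirao alkynylation) should open it by SN2 attack at the benzylic carbon, C2 being deactivated by the neighbouring silyloxymethyl group, to give (2R,3R)-1-(TBS-oxy)-3-[4-(pivaloyloxy)phenyl]-5-(trimethylsilyl)pent-4-yn-2-ol F2. K2CO3 in MeOH should then remove the alkynyl silane and the pivalate to give (2R,3S)-1-(TBS-oxy)-3-(4-hydroxyphenyl)pent-4-yn-2-ol F3. Silylation of its two free hydroxyls (TBSOTf, 2,6-lutidine) comes back to the route at 10.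

2. Step 13 (cycloisomerisation). Closure could leak into the 6-endo mode at the ring B-bearing carbon, or the exocyclic double bond could migrate into the ring during reaction or isolation, with loss of the C3 configuration. The fallback sets out from 17 and never forms an isolable enol lactone. Esterification with (trimethylsilyl)diazomethane in MeOH–toluene should give methyl (2R,3R)-2-(TBS-oxy)-3-[4-(TBS-oxy)phenyl]-5-[4-(TBS-oxy)-3-prenylphenyl]pent-4-ynoate F4. Gold-catalysed hydration with neighbouring ester participation (Ph3PAuCl, AgOTf, 1,4-dioxane–H2O, rt) lets the ester carbonyl oxygen attack C4 through the same five-membered arrangement, and water opens the cyclic oxocarbenium ion directly to the keto ester. This comes back to the route at 19.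

3. Step 14 (methanolysis). Once the ketone is free, enolisation toward C3 could epimerise that centre or expel the C2 silyloxy group, and the aryl silyl ethers could be lost early. The fallback sets out from 18 and avoids base altogether. Acid-catalysed hydrolysis of the enol lactone (p-TsOH (cat.), THF–H2O, rt; C-protonation at C5, then water capture) should give (2R,3S)-2-(TBS-oxy)-3-[4-(TBS-oxy)phenyl]-5-[4-(TBS-oxy)-3-prenylphenyl]-4-oxopentanoic acid F5. Neutral O-methylation with (trimethylsilyl)diazomethane in MeOH–toluene at 0 °C comes back to the route at 19.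

Further compounds
F1 | step 5 | 4-[(2R,3S)-3-(TBS-oxymethyl)oxiran-2-yl]phenyl pivalate | CC(C)(C)[Si](C)(C)OC[C@@H]1O[C@@H]1c1ccc(OC(=O)C(C)(C)C)cc1
F2 | step 5 | (2R,3R)-1-(TBS-oxy)-3-[4-(pivaloyloxy)phenyl]-5-(trimethylsilyl)pent-4-yn-2-ol | CC(C)(C)[Si](C)(C)OC[C@H](O)[C@@H](C#C[Si](C)(C)C)c1ccc(OC(=O)C(C)(C)C)cc1
F3 | step 5 | (2R,3S)-1-(TBS-oxy)-3-(4-hydroxyphenyl)pent-4-yn-2-ol | CC(C)(C)[Si](C)(C)OC[C@H](O)[C@@H](C#C)c1ccc(O)cc1
F4 | step 13 | methyl (2R,3R)-2-(TBS-oxy)-3-[4-(TBS-oxy)phenyl]-5-[4-(TBS-oxy)-3-prenylphenyl]pent-4-ynoate | COC(=O)[C@H](O[Si](C)(C)C(C)(C)C)[C@@H](C#Cc1ccc(O[Si](C)(C)C(C)(C)C)c(CC=C(C)C)c1)c1ccc(O[Si](C)(C)C(C)(C)C)cc1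
F5 | step 14 | (2R,3S)-2-(TBS-oxy)-3-[4-(TBS-oxy)phenyl]-5-[4-(TBS-oxy)-3-prenylphenyl]-4-oxopentanoic acid | OC(=O)[C@H](O[Si](C)(C)C(C)(C)C)[C@@H](C(=O)Cc1ccc(O[Si](C)(C)C(C)(C)C)c(CC=C(C)C)c1)c1ccc(O[Si](C)(C)C(C)(C)C)cc1
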